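The flavanone ring C is cut at O1–C2 and C4–C4a, which reveals a [3+3] union of a phloroglucinol-type phenol (O1, C8a, C4a of ring A) with a strained C2–C3–C4 unit, an enantioenriched 4-aryl β-lactone. The key step exploits the 1,3-relationship between the oxygen-bearing stereocenter C2 and the carbonyl carbon C4: phenoxide opens the lactone at its benzylic carbon with inversion (strain release, sets C2), and the freed carboxyl is closed onto C4a in the same flask. The precursor is a four-membered lactone whose aryl group carries bromine and iodine in place of the acid-labile dienyl and prenyl groups; these are added last by two Stille couplings.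

Key step: step 4

Assumption: in step 3 the quinine-derived silyl ether is taken to deliver the (R)-lactone; if the first run shows the opposite sense, the pseudoenantiomeric O-trimethylsilylquinidine is used and nothing else in the route changes.

Step 1
Reactants: 1 3-bromo-4-hydroxybenzaldehyde
Product: 2 3-bromo-4-hydroxy-5-iodobenzaldehyde
Conditions: NIS, TsOH (cat.), MeCN, rt
Reagents that add atoms: N-iodosuccinimide, O=C1CCC(=O)N1I
Why: Electrophilic aromatic iodination, directed by the phenol to its only free ortho position because the para position carries the formyl group.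

Step 2
Reactants: 2 3-bromo-4-hydroxy-5-iodobenzaldehyde
Product: 3 3-bromo-5-iodo-4-methoxybenzaldehyde
Conditions: MeI, K2CO3, DMF, rt
Reagents that add atoms: iodomethane, CI
Why: Williamson O-methylation of an acidic di-ortho-halogenated phenol, which should proceed cleanly at room temperature.

Step 3
Reactants: 3 3-bromo-5-iodo-4-methoxybenzaldehyde
Product: 4 (R)-4-(3-bromo-5-iodo-4-methoxyphenyl)oxetan-2-one
Conditions: AcCl, i-Pr2NEt, O-trimethylsilylquinine (10 mol %), LiClO4, CH2Cl2/Et2O, −78 °C
Reagents that add atoms: acetyl chloride, CC(=O)Cl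
Why: Catalytic asymmetric ketene–aldehyde [2+2] cycloaddition (acyl halide–aldehyde cyclocondensation), in which ketene made in the flask is captured by the alkaloid as an ammonium enolate that adds to the LiClO4-activated aldehyde and closes to the lactone, the alkaloid selecting the aldehyde face and so setting C4 as (R).

Step 4
Reactants: 4 (R)-4-(3-bromo-5-iodo-4-methoxyphenyl)oxetan-2-one; 5 3,5-bis(benzyloxy)phenol
Product: 8 (S)-5,7-bis(benzyloxy)-2-(3-bromo-5-iodo-4-methoxyphenyl)chroman-4-one, via aryloxy acid 6 (not isolated), via mixed anhydride 7 (not isolated)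
Conditions: Cs2CO3, MeCN, 0 °C to rt; then TFAA, 0 °C to rt
Reagents that add atoms: none
Why: Proposed new method: the cesium phenoxide of 5 attacks the benzylic C4 of lactone 4 in an SN2 alkyl–oxygen cleavage driven by release of the four-ring strain, so the O1–C2 bond forms with inversion and (R)-C4 of the lactone becomes (S)-C2 in carboxylate 6; TFAA then converts 6 into mixed anhydride 7, which acylates the ortho carbon of the trioxygenated ring and forms the C4–C4a bond. The closest known reaction type is the opening of β-propiolactone and β-butyrolactone by phenoxides to 3-aryloxyalkanoic acids with inversion, followed by acid-mediated cyclization to chroman-4-ones; here it is extended to a 4-aryl lactone and run in one flask. Ring C closes in the acylation stage in a 6-exo-trig Friedel–Crafts mode. The only stereocenter, C2, is under substrate control: the configuration set in step 3 is transferred by stereospecific inversion and no catalyst control is needed. The step needs attack by oxygen at the lactone alkyl carbon (not at the acyl carbon and not by a ring carbon) and no ionization at the benzylic carbon; a soft cesium phenoxide in a polar aprotic solvent, the benzylic activation toward SN2, and the two ortho halogens, which twist the 4-methoxy group out of conjugation and disfavour a benzylic cation, should secure this. Because 5 is symmetric, both ortho positions are equivalent and a single chromanone regioisomer should result.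

Step 5
Reactants: 8 (S)-5,7-bis(benzyloxy)-2-(3-bromo-5-iodo-4-methoxyphenyl)chroman-4-one
Product: 9 (S)-2-(3-bromo-5-iodo-4-methoxyphenyl)-5,7-dihydroxychroman-4-one
Conditions: BCl3, pentamethylbenzene, CH2Cl2, −78 °C
Reagents that add atoms: none
Why: Lewis-acid debenzylation of aryl benzyl ethers with pentamethylbenzene as benzyl-cation trap, which at low temperature should spare the hindered methyl ether and both aryl halides and, being base-free, should not open ring C or epimerize C2.

Step 6
Reactants: 9 (S)-2-(3-bromo-5-iodo-4-methoxyphenyl)-5,7-dihydroxychroman-4-one; 10 tributyl(3-methylbut-2-en-1-yl)stannane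
Product: 11 (S)-2-[3-bromo-4-methoxy-5-(3-methylbut-2-en-1-yl)phenyl]-5,7-dihydroxychroman-4-one
Conditions: Pd(PPh3)4 (5 mol %), DMF, 80 °C
Reagents that add atoms: none
Why: Stille coupling in which zerovalent palladium inserts into the C–I bond far faster than into the C–Br bond and the allyl group is delivered through its unsubstituted terminus to give the linear prenyl arene, under neutral conditions that tolerate the free phenols and leave C2 untouched.

Step 7
Reactants: 12 2-methylbut-1-en-3-yne
Product: 13 (E)-tributyl(3-methylbuta-1,3-dien-1-yl)stannane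
Conditions: Bu3SnH, AIBN (cat.), 80 °C
Reagents that add atoms: tributyltin hydride, CCCC[SnH](CCCC)CCCC
Why: Radical hydrostannation of the terminal alkyne, in which the tributylstannyl radical adds to the terminal carbon and reversible addition–elimination should equilibrate the alkenylstannane to the (E) isomer while the 1,1-disubstituted alkene is left alone.

Step 8
Reactants: 11 (S)-2-[3-bromo-4-methoxy-5-(3-methylbut-2-en-1-yl)phenyl]-5,7-dihydroxychroman-4-one; 13 (E)-tributyl(3-methylbuta-1,3-dien-1-yl)stannane
Product: 14 (S)-5,7-dihydroxy-2-{4-methoxy-3-[(E)-3-methylbuta-1,3-dien-1-yl]-5-(3-methylbut-2-en-1-yl)phenyl}chroman-4-one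
Conditions: Pd(PPh3)4 (10 mol %), DMF, 90 °C, dark
Reagents that add atoms: none
Why: Stille coupling of the aryl bromide with the alkenylstannane, which should transfer the dienyl group with retention of the (E) geometry under neutral conditions that leave the free phenols, the prenyl group and the base-sensitive C2 center untouched.

Compound list
1 | 3-bromo-4-hydroxybenzaldehyde | O=Cc1ccc(O)c(Br)c1 | starting material
2 | 3-bromo-4-hydroxy-5-iodobenzaldehyde | O=Cc1cc(Br)c(O)c(I)c1 | intermediate
3 | 3-bromo-5-iodo-4-methoxybenzaldehyde | COc1c(Br)cc(C=O)cc1I | intermediate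
4 | (R)-4-(3-bromo-5-iodo-4-methoxyphenyl)oxetan-2-one | O=C1C[C@@H](O1)c1cc(Br)c(OC)c(I)c1 | intermediate
5 | 3,5-bis(benzyloxy)phenol | Oc1cc(OCc2ccccc2)cc(OCc2ccccc2)c1 | starting material
6 | (S)-3-[3,5-bis(benzyloxy)phenoxy]-3-(3-bromo-5-iodo-4-methoxyphenyl)propanoic acid, formed as its cesium salt | OC(=O)C[C@H](Oc1cc(OCc2ccccc2)cc(OCc2ccccc2)c1)c1cc(Br)c(OC)c(I)c1 | intermediate
7 | mixed anhydride of 6 with trifluoroacetic acid, (S) | O=C(OC(=O)C(F)(F)F)C[C@H](Oc1cc(OCc2ccccc2)cc(OCc2ccccc2)c1)c1cc(Br)c(OC)c(I)c1 | intermediate
8 | (S)-5,7-bis(benzyloxy)-2-(3-bromo-5-iodo-4-methoxyphenyl)chroman-4-one | O=C1C[C@@H](c2cc(Br)c(OC)c(I)c2)Oc2cc(OCc3ccccc3)cc(OCc3ccccc3)c12 | intermediate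
9 | (S)-2-(3-bromo-5-iodo-4-methoxyphenyl)-5,7-dihydroxychroman-4-one | O=C1C[C@@H](c2cc(Br)c(OC)c(I)c2)Oc2cc(O)cc(O)c12 | intermediate
10 | tributyl(3-methylbut-2-en-1-yl)stannane | CCCC[Sn](CCCC)(CCCC)CC=C(C)C | starting material
11 | (S)-2-[3-bromo-4-methoxy-5-(3-methylbut-2-en-1-yl)phenyl]-5,7-dihydroxychroman-4-one | O=C1C[C@@H](c2cc(Br)c(OC)c(CC=C(C)C)c2)Oc2cc(O)cc(O)c12 | intermediate
12 | 2-methylbut-1-en-3-yne | C=C(C)C#C | starting material
13 | (E)-tributyl(3-methylbuta-1,3-dien-1-yl)stannane | C=C(C)/C=C/[Sn](CCCC)(CCCC)CCCC | intermediate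
14 | (S)-5,7-dihydroxy-2-{4-methoxy-3-[(E)-3-methylbuta-1,3-dien-1-yl]-5-(3-methylbut-2-en-1-yl)phenyl}chroman-4-one | C=C(C)/C=C/c1cc([C@@H]2CC(=O)c3c(O)cc(O)cc3O2)cc(CC=C(C)C)c1OC | target

Total step count: 8. Longest linear sequence: 7 (steps 1 to 6 and step 8; step 7 is a one-step branch).

Steps most likely to fail

Step 4 (proposed new method). The phenoxide may attack the lactone acyl carbon, or deprotonate the α-carbon with ring opening to a cinnamate. Carbon alkylation of the electron-rich ring, or partial ionization at the benzylic carbon with erosion of the enantiomeric purity, are also possible. In the second stage the aryloxide may be eliminated from the mixed anhydride. The fallback uses known chemistry, sets out from 4 and returns to the route at 6. Lactone 4 is opened at the acyl carbon (NaOMe cat., MeOH, 0 °C) to methyl (R)-3-(3-bromo-5-iodo-4-methoxyphenyl)-3-hydroxypropanoate F1. Mitsunobu etherification of F1 with 5 (PPh3, DIAD, toluene, 0 °C) inverts the carbinol and should give methyl (S)-3-[3,5-bis(benzyloxy)phenoxy]-3-(3-bromo-5-iodo-4-methoxyphenyl)propanoate F2. Hydrolysis (LiOH, THF/H2O, 0 °C) gives acid 6, now isolated, and TFAA in CH2Cl2 closes it through 7 to 8 as in the second stage of step 4.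

Step 3. The aromatic aldehyde may turn over slowly in the cyclocondensation, or the facial selectivity may be insufficient or of the opposite sense. The fallback sets out from 3 and returns at 4. Roskamp homologation of 3 (ethyl diazoacetate, SnCl2 cat., CH2Cl2, rt) gives ethyl 3-(3-bromo-5-iodo-4-methoxyphenyl)-3-oxopropanoate F3. Asymmetric transfer hydrogenation (RuCl[(R,R)-TsDPEN](p-cymene), HCO2H/Et3N, rt) should give ethyl (R)-3-(3-bromo-5-iodo-4-methoxyphenyl)-3-hydroxypropanoate F4 without touching the aryl halides. Hydrolysis (LiOH, THF/H2O, 0 °C) gives (R)-3-(3-bromo-5-iodo-4-methoxyphenyl)-3-hydroxypropanoic acid F5. Lactonization by carboxyl activation (PhSO2Cl, pyridine, 0 °C) proceeds with retention at the carbinol carbon and returns 4.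

Step 6. The prenyl group may be transferred through its substituted terminus (reverse-prenyl product), and the discrimination between iodide and bromide may be lost at the temperature the allyl transfer needs. The fallback sets out from 9 and returns at 11. Stille coupling of 9 with allyltributylstannane (Pd(PPh3)4, DMF, 70 °C), which has no regiochemical ambiguity, gives (S)-2-[3-bromo-4-methoxy-5-(prop-2-en-1-yl)phenyl]-5,7-dihydroxychroman-4-one F6. Cross-metathesis of F6 with excess 2-methyl-2-butene (second-generation Grubbs catalyst, RuCl2(H2IMes)(PCy3)(=CHPh), CH2Cl2, 40 °C) converts the allyl into the prenyl group and returns 11.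

Further compounds
F1 | step 4 | methyl (R)-3-(3-bromo-5-iodo-4-methoxyphenyl)-3-hydroxypropanoate | COC(=O)C[C@@H](O)c1cc(Br)c(OC)c(I)c1
F2 | step 4 | methyl (S)-3-[3,5-bis(benzyloxy)phenoxy]-3-(3-bromo-5-iodo-4-methoxyphenyl)propanoate | COC(=O)C[C@H](Oc1cc(OCc2ccccc2)cc(OCc2ccccc2)c1)c1cc(Br)c(OC)c(I)c1
F3 | step 3 | ethyl 3-(3-bromo-5-iodo-4-methoxyphenyl)-3-oxopropanoate | CCOC(=O)CC(=O)c1cc(Br)c(OC)c(I)c1
F4 | step 3 | ethyl (R)-3-(3-bromo-5-iodo-4-methoxyphenyl)-3-hydroxypropanoate | CCOC(=O)C[C@@H](O)c1cc(Br)c(OC)c(I)c1
F5 | step 3 | (R)-3-(3-bromo-5-iodo-4-methoxyphenyl)-3-hydroxypropanoic acid | OC(=O)C[C@@H](O)c1cc(Br)c(OC)c(I)c1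
F6 | step 6 | (S)-2-[3-bromo-4-methoxy-5-(prop-2-en-1-yl)phenyl]-5,7-dihydroxychroman-4-one | O=C1C[C@@H](c2cc(Br)c(OC)c(CC=C)c2)Oc2cc(O)cc(O)c12
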